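Cuts: the O3–benzyl bond (the only protecting group), then arene bonds C3–C4 and C1–C6, then the acyl C–O bond to the chain alcohol, then chain bond C16–C17.
Enabling feature: in the only ring, C1 (CO2R), C2 (OH) and C3 (OH) repeat the pattern of C2/C3/C4 of a 4-alkoxyacetoacetate. C4, C5 and C6 are bare CH units and correspond to a symmetrical malonaldehyde equivalent.
Forward, chain first: a C5 + C16 Grignard coupling gives the C21 alcohol. This alcohol traps the acylketene from benzyloxyacetyl Meldrum's acid, and two silylations then give the 1,3-bis(silyloxy)diene.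
Forward, ring last: the benzene ring is closed by [3+3] cyclocondensation with 1,1,3,3-tetramethoxypropane, and hydrogenolysis of the benzyl ether ends the route.
Stereochemistry: C18 (S) comes from the chiral pool with (S)-1-bromo-2-methylbutane, and no later step makes or breaks a bond at this carbon.

Key step: step 6

Assumption: the silyl enol ethers are expected as E/Z mixtures and the two non-aromatic intermediates of the ring closure as diastereomer mixtures; aromatisation erases all of this, so those SMILES leave these elements open.

Step 1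
Reactants: 1 (S)-1-bromo-2-methylbutane; 2 16-bromohexadecan-1-ol
Product: 4 (S)-18-methylicosan-1-ol, via (S)-2-methylbutylmagnesium bromide 3 (not isolated)
Conditions: 1 (2.5 equiv), Mg, THF, reflux; then added slowly to 2, Li2CuCl4 (3 mol%), N-methylpyrrolidinone (4 equiv), THF, 0 → 20 °C; aq NH4Cl
Reagents that add atoms: magnesium, [Mg] (kept only in intermediate 3)
Why: Copper-catalysed sp3–sp3 Grignard cross-coupling (Kochi–Tamura type) is routine for primary alkyl bromides; one equivalent of 3 is spent on the O–H proton, and the stereocentre lies beta to magnesium, so it should be carried through unchanged.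

Step 2
Reactants: 5 benzyloxyacetyl chloride; 6 Meldrum's acid (2,2-dimethyl-1,3-dioxane-4,6-dione)
Product: 7 5-[2-(benzyloxy)-1-hydroxyethylidene]-2,2-dimethyl-1,3-dioxane-4,6-dione (enol form of benzyloxyacetyl Meldrum's acid)
Conditions: pyridine (2.2 equiv), CH2Cl2, 0 → 20 °C; dilute aq HCl wash
Reagents that add atoms: none
Why: C-acylation of the acidic methylene of Meldrum's acid by an acid chloride with pyridine is the standard entry to acyl Meldrum's acids, and the benzyl ether takes no part.

Step 3
Reactants: 7 benzyloxyacetyl Meldrum's acid; 4 (S)-18-methylicosan-1-ol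
Product: 9 (S)-18-methylicosyl 4-(benzyloxy)-3-oxobutanoate, via (benzyloxyacetyl)ketene 8 (not isolated)
Conditions: 7 (1.1 equiv), toluene, 110 °C, 3 h
Reagents that add atoms: none
Why: Thermal fragmentation of an acyl Meldrum's acid (loss of acetone and CO2) gives an acylketene that a primary alcohol traps as the beta-keto ester under neutral conditions, so about one equivalent of the valuable alcohol should suffice.

Step 4
Reactants: 9 (S)-18-methylicosyl 4-(benzyloxy)-3-oxobutanoate
Product: 10 (S)-18-methylicosyl 4-(benzyloxy)-3-(trimethylsilyloxy)but-2-enoate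
Conditions: Me3SiCl (1.8 equiv), Et3N (1.6 equiv), toluene, 20 °C, 48 h; filtration under Ar, used crude
Reagents that add atoms: chlorotrimethylsilane, C[Si](C)(C)Cl
Why: Soft O-silylation of a strongly enolised beta-keto ester with Me3SiCl/Et3N is the usual first stage of 1,3-bis(silyloxy)diene synthesis and affects neither the ester nor the benzyl ether.

Step 5
Reactants: 10 (S)-18-methylicosyl 4-(benzyloxy)-3-(trimethylsilyloxy)but-2-enoate
Product: 12 4-(benzyloxy)-1-[(S)-18-methylicosyloxy]-1,3-bis(trimethylsilyloxy)buta-1,3-diene, via lithium dienolate 11 (not isolated)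
Conditions: LiN(iPr)2 (1.5 equiv), THF, −78 °C, 1 h; Me3SiCl (1.8 equiv), −78 → 20 °C; hexane, filtration under Ar, used crude
Reagents that add atoms: chlorotrimethylsilane, C[Si](C)(C)Cl; lithium diisopropylamide, [Li+].CC(C)[N-]C(C)C (lithium kept only in intermediate 11)
Why: Kinetic gamma-deprotonation of a 3-silyloxy-2-enoate with a hindered lithium amide gives an extended dienolate that is silylated at the ester oxygen, which is the established route to 4-alkoxy-1,3-bis(silyloxy)buta-1,3-dienes.

Step 6
Reactants: 12 4-(benzyloxy)-1-[(S)-18-methylicosyloxy]-1,3-bis(trimethylsilyloxy)buta-1,3-diene; 13 1,1,3,3-tetramethoxypropane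
Product: 16 (S)-18-methylicosyl 3-(benzyloxy)-2-hydroxybenzoate, via open-chain Mukaiyama adduct 14 (not isolated), via dimethoxycyclohexanone carboxylate 15 (not isolated)
Conditions: 13 (1.1 equiv), Me3SiOTf (10 mol%), CH2Cl2, −78 → 20 °C, 14 h; then 10% aq HCl, 20 °C
Reagents that add atoms: none
Why: Me3SiOTf abstracts a methoxy group from 13, and the oxocarbenium ion is intercepted by C4 of diene 12, the terminus that carries OBn (vinylogous Mukaiyama addition, arene bond C3–C4), which releases Me3SiOMe, returns the silyl triflate and leaves the 3-silyloxy-2-enoate 14. The second acetal is ionised in the same way and the enol carbon next to the ester attacks it in a 6-(enolendo)-exo-trig closure (arene bond C1–C6) to give 15, the only ring closed in the step; acid then expels the two remaining ring methoxy groups as methanol, and enolisation of the C2 ketone should deliver the phenol. The closest known reaction type is the formal [3+3] cyclocondensation of 1,3-bis(silyloxy)buta-1,3-dienes, 4-alkoxy members included, with malonaldehyde bis(acetals) to salicylates, run either with stoichiometric TiCl4 or with catalytic Me3SiOTf. No stereocentre is set, because the centres that appear in 14 and 15 are erased on aromatisation and C18 of the chain is remote and unactivated. Regioselectivity is secured by the substrates, since 13 is symmetrical and either order of the two C–C bond formations leads to the same arene with ester, free 2-OH and 3-OBn in sequence. Chemoselectivity concerns the benzyl ether, and the catalytic silyl triflate is chosen because a full equivalent of TiCl4 could chelate O2 and O3 of the product on warming and strip the benzyl group, whereas the saturated alkyl ester is inert to either acid.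

Step 7
Reactants: 16 (S)-18-methylicosyl 3-(benzyloxy)-2-hydroxybenzoate
Product: 17 gentiside H, (S)-18-methylicosyl 2,3-dihydroxybenzoate
Conditions: H2 (1 atm), Pd/C (10 wt% Pd), EtOAc, 20 °C
Reagents that add atoms: none
Why: Catalytic hydrogenolysis of an aryl benzyl ether over Pd/C is neutral and should leave the alkyl ester, the arene and the remote stereocentre untouched.

Compound list
1 | (S)-1-bromo-2-methylbutane | CC[C@H](C)CBr | starting material
2 | 16-bromohexadecan-1-ol | OCCCCCCCCCCCCCCCCBr | starting material
3 | (S)-2-methylbutylmagnesium bromide | CC[C@H](C)C[Mg]Br | intermediate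
4 | (S)-18-methylicosan-1-ol | CC[C@H](C)CCCCCCCCCCCCCCCCCO | intermediate
5 | benzyloxyacetyl chloride | O=C(Cl)COCc1ccccc1 | starting material
6 | Meldrum's acid (2,2-dimethyl-1,3-dioxane-4,6-dione) | CC1(C)OC(=O)CC(=O)O1 | starting material
7 | 5-[2-(benzyloxy)-1-hydroxyethylidene]-2,2-dimethyl-1,3-dioxane-4,6-dione | CC1(C)OC(=O)C(=C(O)COCc2ccccc2)C(=O)O1 | intermediate
8 | (benzyloxyacetyl)ketene, 4-(benzyloxy)but-1-ene-1,3-dione | O=C=CC(=O)COCc1ccccc1 | intermediate
9 | (S)-18-methylicosyl 4-(benzyloxy)-3-oxobutanoate | CC[C@H](C)CCCCCCCCCCCCCCCCCOC(=O)CC(=O)COCc1ccccc1 | intermediate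
10 | (S)-18-methylicosyl 4-(benzyloxy)-3-(trimethylsilyloxy)but-2-enoate | CC[C@H](C)CCCCCCCCCCCCCCCCCOC(=O)C=C(O[Si](C)(C)C)COCc1ccccc1 | intermediate
11 | lithium 4-(benzyloxy)-1-[(S)-18-methylicosyloxy]-3-(trimethylsilyloxy)buta-1,3-dien-1-olate | CC[C@H](C)CCCCCCCCCCCCCCCCCOC([O-])=CC(O[Si](C)(C)C)=COCc1ccccc1.[Li+] | intermediate
12 | 4-(benzyloxy)-1-[(S)-18-methylicosyloxy]-1,3-bis(trimethylsilyloxy)buta-1,3-diene | CC[C@H](C)CCCCCCCCCCCCCCCCCOC(O[Si](C)(C)C)=CC(O[Si](C)(C)C)=COCc1ccccc1 | intermediate
13 | 1,1,3,3-tetramethoxypropane | COC(OC)CC(OC)OC | starting material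
14 | (S)-18-methylicosyl 4-(benzyloxy)-5,7,7-trimethoxy-3-(trimethylsilyloxy)hept-2-enoate | CC[C@H](C)CCCCCCCCCCCCCCCCCOC(=O)C=C(O[Si](C)(C)C)C(OCc1ccccc1)C(OC)CC(OC)OC | intermediate
15 | (S)-18-methylicosyl 3-(benzyloxy)-4,6-dimethoxy-2-oxocyclohexane-1-carboxylate | CC[C@H](C)CCCCCCCCCCCCCCCCCOC(=O)C1C(OC)CC(OC)C(OCc2ccccc2)C1=O | intermediate
16 | (S)-18-methylicosyl 3-(benzyloxy)-2-hydroxybenzoate | CC[C@H](C)CCCCCCCCCCCCCCCCCOC(=O)c1cccc(OCc2ccccc2)c1O | intermediate
17 | gentiside H, (S)-18-methylicosyl 2,3-dihydroxybenzoate | CC[C@H](C)CCCCCCCCCCCCCCCCCOC(=O)c1cccc(O)c1O | target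

Total step count: 7. Longest linear sequence: 6 steps (steps 1, 3, 4, 5, 6, 7). The branch through step 2 is equally long.

Steps most likely to fail

Step 6. Three processes could spoil the step:
- Intermolecular capture of the oxocarbenium ions could outrun ring closure, either by oligomerisation of the three-carbon unit or by two acetal units adding to one diene.
- Adventitious acid could protodesilylate the diene.
- The sequence could stall before the second methanol is lost.

In the fallback the arene is bought instead of built. It sets out from alcohol 4. Carbodiimide esterification with commercial 2,3-bis(benzyloxy)benzoic acid (N-ethyl-N'-(3-dimethylaminopropyl)carbodiimide hydrochloride, 4-dimethylaminopyridine, CH2Cl2, 20 °C) should give (S)-18-methylicosyl 2,3-bis(benzyloxy)benzoate F1. Hydrogenolysis of both benzyl ethers (H2, Pd/C, EtOAc) rejoins the route at 17.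

Step 5. Gamma-deprotonation could stay incomplete because the waxy ester crystallises from THF at −78 °C. The silyl groups could also be lost by hydrolysis during handling, since a diene of this mass cannot be purified by distillation. The fallback carries out the silylations and the ring construction on a small methyl ester and attaches the chain afterwards, which keeps the same ring disconnection. It sets out from 7:
- Refluxing methanol should give methyl 4-(benzyloxy)-3-oxobutanoate F2.
- Me3SiCl/Et3N should give methyl 4-(benzyloxy)-3-(trimethylsilyloxy)but-2-enoate F3.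
- LiN(iPr)2 followed by Me3SiCl should give 4-(benzyloxy)-1-methoxy-1,3-bis(trimethylsilyloxy)buta-1,3-diene F4.
- Cyclocondensation with 13 under the conditions of step 6 should give methyl 3-(benzyloxy)-2-hydroxybenzoate F5.
- LiOH in aqueous THF should give 3-(benzyloxy)-2-hydroxybenzoic acid F6.
- Mitsunobu esterification of F6 with 4 (PPh3, diisopropyl azodicarboxylate, THF, 0 → 20 °C) rejoins the route at 16. The carboxylic acid is far more acidic than the hydrogen-bonded phenol, so it should react selectively.

Step 1. The alkylcopper species could undergo homocoupling and beta-hydride loss, and the C–Br bond could be reduced. Turnover could also be sluggish if the magnesium alkoxide of the bromo alcohol precipitates. The fallback makes the same junction as a C16=C17 double bond by Wittig olefination and sets out from 2.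
- PPh3 in refluxing MeCN should give (16-hydroxyhexadecyl)triphenylphosphonium bromide F7.
- Commercial (S)-2-methylbutan-1-ol is oxidised to (S)-2-methylbutanal F8 (NaOCl, KBr, 2,2,6,6-tetramethylpiperidin-1-oxyl at 1 mol%, CH2Cl2/water, 0 °C).
- The ylide from F7 (NaN(SiMe3)2, 2 equiv, THF) is treated with F8 at −78 °C to limit enolisation. This should give (16Z,18S)-18-methylicos-16-en-1-ol F9.
- Diimide reduction (p-toluenesulfonyl hydrazide, NaOAc, aqueous THF, reflux) cannot move the double bond into the stereocentre and rejoins the route at 4.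

Further compounds
F1 | step 6 | (S)-18-methylicosyl 2,3-bis(benzyloxy)benzoate | CC[C@H](C)CCCCCCCCCCCCCCCCCOC(=O)c1cccc(OCc2ccccc2)c1OCc3ccccc3
F2 | step 5 | methyl 4-(benzyloxy)-3-oxobutanoate | COC(=O)CC(=O)COCc1ccccc1
F3 | step 5 | methyl 4-(benzyloxy)-3-(trimethylsilyloxy)but-2-enoate | COC(=O)C=C(O[Si](C)(C)C)COCc1ccccc1
F4 | step 5 | 4-(benzyloxy)-1-methoxy-1,3-bis(trimethylsilyloxy)buta-1,3-diene | COC(O[Si](C)(C)C)=CC(O[Si](C)(C)C)=COCc1ccccc1
F5 | step 5 | methyl 3-(benzyloxy)-2-hydroxybenzoate | COC(=O)c1cccc(OCc2ccccc2)c1O
F6 | step 5 | 3-(benzyloxy)-2-hydroxybenzoic acid | OC(=O)c1cccc(OCc2ccccc2)c1O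
F7 | step 1 | (16-hydroxyhexadecyl)triphenylphosphonium bromide | OCCCCCCCCCCCCCCCC[P+](c1ccccc1)(c1ccccc1)c1ccccc1.[Br-]
F8 | step 1 | (S)-2-methylbutanal | CC[C@H](C)C=O
F9 | step 1 | (16Z,18S)-18-methylicos-16-en-1-ol | CC[C@H](C)/C=C\CCCCCCCCCCCCCCCO
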